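Picture a one-step world: starting material goes straight to target, its loss is pseudo-first-order, and the constant k is a fixed κ times the charged free catalyst.

| flask | starting material | coupling partner | protic impurity | free catalyst | remark | time |
|---|---|---|---|---|---|---|
| south-east | 0.80 M | 1.6 M | 0.080 M | 22 mM | run made earlier |  |
| north-east | 0.80 M | 1.6 M | 0.080 M | 35 mM | run made earlier |  |
| north-west | 0.80 M | 1.6 M | 0.040 M | 16 mM | run made earlier |  |
| flask | 0.80 M | 1.60 M | 0.0800 M | 16 mM |  | 15 h |

| run | time / h | catalyst intermediate B / % | starting material / % | target / % | catalyst intermediate C / % |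
|---|---|---|---|---|---|
| south-east | 0.833 | 0.4 | 97.7 | 2.2 | 0.8 |
| south-east | 2.50 | 0.5 | 94.5 | 7.9 | 0.4 |
| south-east | 4.00 | 0 | 91.4 | 9.7 | 0 |
| south-east | 6.00 | 0.1 | 85.5 | 15.0 | 0 |
| south-east | 10.0 | 0 | 78.1 | 22.8 | 0 |
| south-east | 12.0 | 0 | 74.3 | 26.5 | 0 |
| south-east | 15.0 | 0.4 | 68.9 | 30.8 | 0.1 |
| north-east | 1.33 | 0.3 | 95.1 | 4.3 | 0.8 |
| north-east | 2.00 | 0 | 91.9 | 7.4 | 0.8 |
| north-east | 3.00 | 0.6 | 88.8 | 11.9 | 0 |
| north-east | 4.00 | 0.4 | 85.5 | 15.3 | 0.4 |
| north-east | 6.00 | 1.2 | 78.7 | 21.0 | 0 |
| north-east | 10.0 | 0 | 66.9 | 33.3 | 0.5 |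
| north-east | 15.0 | 1.0 | 55.2 | 44.4 | 0 |
| north-west | 1.33 | 0.4 | 97.5 | 2.1 | 0.2 |
| north-west | 2.50 | 0.5 | 95.1 | 4.0 | 0.7 |
| north-west | 4.00 | 0.4 | 93.4 | 6.2 | 0.3 |
| north-west | 8.00 | 0 | 85.0 | 13.2 | 0.6 |
| north-west | 15.0 | 1.0 | 74.6 | 24.4 | 0.4 |

(readings scatter by 0.5 percentage points)

- where most of what was charged as starting material, at 15 h is found (catalyst intermediate C / catalyst intermediate B / target / starting material)
- the largest share itself, whichever of these holds it, in percent of the starting material charged

- the numbers in the tables scatter with a standard deviation of 0.5 percentage points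

I test that picture with one division. From the last north-east reading, κ = −ln(fraction left)/(catalyst × time) = 1.13 M⁻¹ h⁻¹, the turnover constant.

| run | free catalyst | protic impurity | κ read |
|---|---|---|---|
| south-east | 22 mM | 0.080 M | 1.13 M⁻¹ h⁻¹ |
| north-east | 35 mM | 0.080 M | 1.13 M⁻¹ h⁻¹ |
| north-west | 16 mM | 0.040 M | 1.22 M⁻¹ h⁻¹ |

The two runs at the flask's impurity level read alike, and north-west, with less impurity and less catalyst than either, reads somewhat higher. So I take the north-east value.

Now the ladder for the flask, fastest rung first. Catalyst intermediates B and C read 0.4% and 0.8% at 0.833 h in south-east and stay near the scatter after that, so I carry neither as a share of the charge. The flask's catalyst charge is 2.00% of its starting material, so the contest is between starting material and target. Next comes the slow rung: k = 0.0181 h⁻¹, a half-life of 38.3 h. The asked 15 h falls short of that, so starting material stays ahead, at 76.2% by my reckoning.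

The forecast says starting material, at 76%, on the grounds that “the rate is linear in catalyst”.

The flask gives starting material, at 75.7%.

    starting material + catalyst intermediate A ⇌ catalyst intermediate B (K = 2.50 M⁻¹, k = 7.89 M⁻¹ h⁻¹)
    coupling partner + free catalyst ⇌ catalyst intermediate A (K = 0.310 M⁻¹, k = 2.64 M⁻¹ h⁻¹)
    coupling partner + protic impurity → quenched reagent (k = 1.19 M⁻¹ h⁻¹)
    catalyst intermediate B ⇌ by-product + catalyst intermediate C (K = 21.0 M, k = 8.03 h⁻¹)
    catalyst intermediate C → free catalyst + target (k = 77.2 h⁻¹)

After 15.0 h the flask also holds a form absent from the readings, catalyst intermediate A, at 20.4% of the catalyst, while free catalyst stands at 67.0% after 1.50 h and 69.9% after 15.0 h. Against the flask's 75.7%, κ gave 76.2%. For a neighbour flask charged with 0.064 M of free catalyst, the same κ gives 33.8%, and that neighbour holds 33.6% starting material after 15.0 h.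

The data were computed with constants of no real substance; scatter was added.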